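If a ligand took catalyst out of service one for one (stoichiometric poisoning), the working catalyst would be charge minus ligand, and I began with that bench rule.

in all of them: left-handed substrate 14 mM; right-handed substrate 14 mM
- red: reagent 28 mM; free catalyst 7 µM; added ligand 3 µM; run made earlier
- green: reagent 28 mM; free catalyst 7 µM; added ligand 12 µM; run made earlier
- flask: reagent 28.0 mM; free catalyst 7.0 µM; added ligand 6.0 µM; time 20 min

| run | time / min | left-handed product / % | right-handed product / % |
|---|---|---|---|
| red | 1.00 | 9.8 | 4.4 |
| red | 3.00 | 22.0 | 9.8 |
| red | 6.00 | 35.9 | 15.2 |
| red | 8.00 | 41.8 | 17.8 |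
| red | 12.0 | 49.6 | 20.2 |
| red | 15.0 | 54.3 | 21.2 |
| green | 1.33 | 5.5 | 2.2 |
| green | 2.00 | 9.3 | 3.8 |
| green | 4.00 | 16.2 | 6.6 |
| green | 6.00 | 22.3 | 9.8 |
| green | 10.0 | 29.8 | 13.4 |
| green | 15.0 | 39.1 | 15.5 |

(readings scatter by 0.5 percentage points)

- excess of left-handed product over right-handed product in the product at 2.0 min
- excess of left-handed product over right-handed product in the product at 20 min
- part of the left-handed substrate and right-handed substrate charged together that has reacted at 20 min

The rule gave the flask a quarter of red's working catalyst. Its border is a ligand-to-catalyst ratio of one. The flask stood just below it at 0.857, and green stood above it at 1.71. There the rule leaves no working catalyst, yet green had converted 54.6% by 15.0 min. So I dropped the rule and compared clocks. Green reached 32.1% at 6.00 min and red reached 31.8% at 3.00 min, which gave a reading of s = 0.500 for green's clock against red's. I took speed as proportional to 1/(K + L), with L the ligand charged and K a ligand level read from the two runs: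

K = (s·L_green − L_red)/(1 − s) = 6.00 µM

a = (K + L_red)/(K + L) = 0.750

This a, the pace factor, is my estimate of a flask's speed relative to red at equal conversion, with the charges other than the ligand held at red's.

The flask's 20 min was therefore worth 15.0 min of red, where red showed 75.5% reacted and an excess of 43.8%. Its 2.0 min was worth 1.50 min, between red readings with excesses of 38.0% and 38.4%.

The forecast gave excesses of 39% early and 43% late with 75% reacted, taking a rate of about 0.73 of red's where I had 0.750, and reasoning that “the ligand seems to change only the rate”.

The flask gave excesses of 37.1% early and 44.6% late with 74.1% reacted. At 2.00 min the idle complex held 40.4% of the catalyst charged, while 52.9% of the added ligand's charge stood free. Used once more, a put the flask's 10.0 min at 7.50 min of red, between red's 51.1% and 59.6%; the flask's products then summed to 56.8%.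

    reagent + catalyst intermediate B → free catalyst + right-handed product (k = 210 M⁻¹ s⁻¹)
    reagent + free catalyst → spent catalyst (k = 0.330 M⁻¹ s⁻¹)
    free catalyst + added ligand ⇌ idle complex, settled at all times (K = 1.20 × 10⁶ M⁻¹)
    left-handed substrate ⇌ right-handed substrate (k = 0.00260 s⁻¹)
    free catalyst + right-handed substrate ⇌ catalyst intermediate B (K = 320 M⁻¹, k = 9300 M⁻¹ s⁻¹)
    free catalyst + left-handed substrate ⇌ catalyst intermediate A (K = 210 M⁻¹, k = 3800 M⁻¹ s⁻¹)
    reagent + catalyst intermediate A → free catalyst + left-handed product (k = 5300 M⁻¹ s⁻¹)

For a neighbour flask charged with 2.40 µM of added ligand, the pace factor estimated its speed relative to this flask at 1.43, and treating what is left as an exponential decay on that faster clock gave an estimate of 85.5% reacted. The simulation gave 82.8%.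

The data were generated by integration on assumed constants; the scatter is artificial.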